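**Assumption:** Cudraphenone D has no stereocenter and no E/Z-stereogenic alkene (both prenyl groups end in CMe2), so it is a single achiral compound and no stereocontrol is needed.

## Retrosynthetic overview

1. No ring is built: ring B comes from resorcinol and ring A from 3-bromophenol. The last step is global removal of three MOM ethers.
2. Key disconnection is the ring A aryl–C(=O) bond, made by a Pd-catalyzed, phenoxide-directed formyl C–H arylation of a ring-B salicylaldehyde with a ring-A aryl iodide.
3. Ring-B salicylaldehyde: resorcinol → bis-MOM ether → C2 prenylation by directed ortho-metalation → Ir-catalyzed C–H borylation/oxidation for the third oxygen → ortho-formylation.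
4. Ring-A aryl iodide: 3-bromophenol → MOM ether → LDA metalation between Br and OMOM, prenylation → Br to I.
5. Both prenyl groups come from prenyl bromide and are installed before the fragments are joined.

## Route

**Step 1**
Reactants: 1, resorcinol
Product: 2, 1,3-bis(methoxymethoxy)benzene
Conditions: MOMCl, i-Pr2NEt, CH2Cl2, 0 °C → rt
Reagents that add atoms: chloromethyl methyl ether (MOMCl), COCCl
Why: Base-mediated O-alkylation of both phenols (MOM protection, Williamson type) gives the acetal ethers that later direct ortho-metalation.

**Step 2**
Reactants: 2, 1,3-bis(methoxymethoxy)benzene; 3, prenyl bromide (1-bromo-3-methylbut-2-ene)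
Product: 4, 1,3-bis(methoxymethoxy)-2-(3-methylbut-2-en-1-yl)benzene
Conditions: n-BuLi, THF, 0 °C; then CuBr·SMe2, prenyl bromide, −78 °C → rt
Reagents that add atoms: none besides reactant 3 (prenyl bromide, CC(C)=CCBr)
Why: Directed ortho-metalation occurs at C2, flanked by both OMOM groups, and the arylcopper is allylated at the unhindered α-carbon of prenyl bromide (SN2) to give the linear prenyl arene.

**Step 3**
Reactants: 4, 1,3-bis(methoxymethoxy)-2-(3-methylbut-2-en-1-yl)benzene
Product: 5, 3,5-bis(methoxymethoxy)-4-(3-methylbut-2-en-1-yl)phenol
Conditions: [Ir(OMe)(cod)]2 (1.5 mol %), dtbpy (3 mol %), B2pin2, THF, 70 °C; then 30% H2O2, aq NaOH, 0 °C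
Reagents that add atoms: hydrogen peroxide, OO (supplies the phenolic oxygen; boron from B2pin2 is only transient)
Why: Sterically controlled Ir-catalyzed aromatic C–H borylation picks the only C–H without an ortho substituent (C5, meta to both OMOM groups), and alkaline peroxide oxidation of the aryl boronate gives the phenol without touching the trisubstituted alkene.

**Step 4**
Reactants: 5, 3,5-bis(methoxymethoxy)-4-(3-methylbut-2-en-1-yl)phenol
Product: 6, 6-hydroxy-2,4-bis(methoxymethoxy)-3-(3-methylbut-2-en-1-yl)benzaldehyde
Conditions: MgCl2, Et3N, (CH2O)n, MeCN, 80 °C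
Reagents that add atoms: paraformaldehyde (formaldehyde), C=O
Why: In the Casnati–Skattebøl ortho-formylation the magnesium phenoxide delivers formaldehyde only ortho to OH (the two ortho sites are equivalent and para is blocked by prenyl), and hydride transfer to a second formaldehyde gives the salicylaldehyde under basic conditions that preserve MOM and prenyl.

**Step 5**
Reactants: 7, 3-bromophenol
Product: 8, 1-bromo-3-(methoxymethoxy)benzene
Conditions: MOMCl, i-Pr2NEt, CH2Cl2, 0 °C → rt
Reagents that add atoms: chloromethyl methyl ether (MOMCl), COCCl
Why: Standard MOM protection (O-alkylation) installs the directing group for the next metalation.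

**Step 6**
Reactants: 8, 1-bromo-3-(methoxymethoxy)benzene; 3, prenyl bromide
Product: 9, 1-bromo-3-(methoxymethoxy)-2-(3-methylbut-2-en-1-yl)benzene
Conditions: LDA, THF, −78 °C; then CuBr·SMe2, prenyl bromide, −78 → 0 °C
Reagents that add atoms: none besides reactant 3 (prenyl bromide, CC(C)=CCBr)
Why: Directed ortho-metalation with the non-nucleophilic amide base removes the C2 proton acidified by both Br and OMOM without Br/Li exchange (kept at −78 °C to avoid benzyne formation), and the arylcopper undergoes SN2 allylation with prenyl bromide.

**Step 7**
Reactants: 9, 1-bromo-3-(methoxymethoxy)-2-(3-methylbut-2-en-1-yl)benzene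
Product: 10, 1-iodo-3-(methoxymethoxy)-2-(3-methylbut-2-en-1-yl)benzene
Conditions: n-BuLi, THF, −78 °C; then I2
Reagents that add atoms: iodine, II
Why: Lithium–bromine exchange outruns any deprotonation at −78 °C and iodine traps the aryllithium, giving the aryl iodide needed for mild oxidative addition; the halogen is switched after the LDA step because 2-lithio iodoarenes are prone to halogen dance.

**Step 8**
Reactants: 6, 6-hydroxy-2,4-bis(methoxymethoxy)-3-(3-methylbut-2-en-1-yl)benzaldehyde; 10, 1-iodo-3-(methoxymethoxy)-2-(3-methylbut-2-en-1-yl)benzene
Product: 11, [6-hydroxy-2,4-bis(methoxymethoxy)-3-(3-methylbut-2-en-1-yl)phenyl][3-(methoxymethoxy)-2-(3-methylbut-2-en-1-yl)phenyl]methanone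
Conditions: Pd(OAc)2 (5 mol %), PCy3·HBF4 (10 mol %), PivOH (30 mol %), Cs2CO3, DMA, 90 °C, Ar
Reagents that add atoms: none
Why: Proposed new method: a carboxylate-assisted Pd(0)/Pd(II) formyl C–H arylation directed by the native ortho-phenoxide, in which oxidative addition of 10 gives ArPd(II)I, the cesium phenoxide of 6 displaces iodide and holds Pd next to the formyl C–H, pivalate-assisted C–H cleavage gives a five-membered O,C(acyl)-palladacycle (decarbonylation would need a four-membered ring, so CO is retained), and the bulky phosphine drives acyl–aryl reductive elimination to the chelated 2-hydroxybenzophenone; the closest known reaction type is the ligand-free Pd-catalyzed coupling of simple salicylaldehydes with unhindered aryl iodides (chelation-assisted aldehyde C–H arylation, related to Rh-catalyzed salicylaldehyde hydroacylation), which to my knowledge has not been shown for a 2,6-dioxygenated aldehyde, an ortho-allylated aryl iodide, or with a phosphine/pivalate catalyst.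

**Step 9**
Reactants: 11, the tris-MOM benzophenone
Product: 12, Cudraphenone D, [3-hydroxy-2-(3-methylbut-2-en-1-yl)phenyl][2,4,6-trihydroxy-3-(3-methylbut-2-en-1-yl)phenyl]methanone
Conditions: 3 M aq HCl, MeOH, rt → 40 °C, stopped at full conversion
Reagents that add atoms: none
Why: Acid-catalyzed acetal hydrolysis removes all three MOM ethers under dilute methanolic HCl, where MOM cleavage is faster than proton-initiated cyclization of the ortho-prenylphenols to chromans; no stereocenter is involved.

## Compound list

1 | resorcinol (benzene-1,3-diol) | Oc1cccc(O)c1 | starting material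
2 | 1,3-bis(methoxymethoxy)benzene | COCOc1cccc(OCOC)c1 | intermediate
3 | prenyl bromide (1-bromo-3-methylbut-2-ene) | CC(C)=CCBr | starting material
4 | 1,3-bis(methoxymethoxy)-2-(3-methylbut-2-en-1-yl)benzene | COCOc1cccc(OCOC)c1CC=C(C)C | intermediate
5 | 3,5-bis(methoxymethoxy)-4-(3-methylbut-2-en-1-yl)phenol | COCOc1cc(O)cc(OCOC)c1CC=C(C)C | intermediate
6 | 6-hydroxy-2,4-bis(methoxymethoxy)-3-(3-methylbut-2-en-1-yl)benzaldehyde | O=Cc1c(O)cc(OCOC)c(CC=C(C)C)c1OCOC | intermediate
7 | 3-bromophenol | Oc1cccc(Br)c1 | starting material
8 | 1-bromo-3-(methoxymethoxy)benzene | COCOc1cccc(Br)c1 | intermediate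
9 | 1-bromo-3-(methoxymethoxy)-2-(3-methylbut-2-en-1-yl)benzene | COCOc1cccc(Br)c1CC=C(C)C | intermediate
10 | 1-iodo-3-(methoxymethoxy)-2-(3-methylbut-2-en-1-yl)benzene | COCOc1cccc(I)c1CC=C(C)C | intermediate
11 | [6-hydroxy-2,4-bis(methoxymethoxy)-3-(3-methylbut-2-en-1-yl)phenyl][3-(methoxymethoxy)-2-(3-methylbut-2-en-1-yl)phenyl]methanone | CC(C)=CCc1c(OCOC)cccc1C(=O)c1c(O)cc(OCOC)c(CC=C(C)C)c1OCOC | intermediate
12 | Cudraphenone D, [3-hydroxy-2-(3-methylbut-2-en-1-yl)phenyl][2,4,6-trihydroxy-3-(3-methylbut-2-en-1-yl)phenyl]methanone | CC(C)=CCc1c(O)cccc1C(=O)c1c(O)cc(O)c(CC=C(C)C)c1O | target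

## Summary

**Total step count:** 9

**Longest linear sequence:** 6 (steps 1, 2, 3, 4, 8, 9); the ring-A branch is steps 5, 6, 7, then 8, 9.

**Three steps most likely to fail:**

- **Step 8 (proposed new formyl C–H arylation).** The hindered, electron-rich partners may react slowly, or give diaryl ether or biaryl by-products. Fallback with known chemistry: protect the phenol of 6 as a MOM ether, add the aryllithium made from bromide 9 (n-BuLi, −78 °C) to the aldehyde, oxidize the diarylcarbinol with Dess–Martin periodinane, then deprotect as in step 9.
- **Step 3 (Ir-catalyzed borylation with the prenyl alkene present).** Alkene hydroboration or vinylic borylation may compete. Fallback: borylate and oxidize before the alkene exists, i.e. convert 2 to 3,5-bis(methoxymethoxy)phenol, protect it as the TIPS ether, metalate between the two OMOM groups and prenylate with Cu mediation, then remove TIPS with TBAF to reach 5.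
- **Step 9 (acidic MOM removal next to ortho-prenylphenols).** Chroman formation or alkene hydration may occur. Fallback: carry the three hydroxyls as SEM ethers, which direct the same ortho-metalations, and unmask with fluoride (TBAF in DMPU) instead of Brønsted acid.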